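**Retrosynthetic overview**
1. Ring D is closed last: the C8–C15 bond forms by oxidative cyclization (divalent palladium) of the C7 lactone silyl ketene acetal onto a C13 isopropenyl group; C15 oxidation and exo-face hydrogenation then give the C15 ketone and the C16 methyl.
2. Ring C comes before it: the C9–C11 bond forms by SmI2 ketyl–olefin closure onto the C8=C9 spiro δ-lactone, and C11 is then set by oxidation and equatorial hydride delivery. The δ-lactone comes from ester aldol and dehydration between a C20 ester (side chain from (4S)-limonene oxide) and the C9 aldehyde.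
3. Key disconnection: ring A carries the contiguous array C10 (quaternary) – C5 (H, C6 carboxyl) – C4 (quaternary, C18 methyl and C19H2–O). It is made by a ring-contracting Ireland–Claisen rearrangement of a δ-lactone (C6 carbonyl, ring oxygen on C2, (E)-C3=C4 alkenyl group on C2) that forms C4–C5; the C19–O–C6 γ-lactone follows.
4. The Claisen lactone comes from (R)-5-(hydroxymethyl)butyrolactone: two α-alkylations build C10 against the C2 carbinol, then reduction, lactone transposition and Wittig olefination.
5. Ring order: A (with γ-lactone), then δ-lactone, then C, then D.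

Key step: step 13

Assumption: ent-kaurane numbering is used throughout; the C11 hydroxyl is read from the SMILES as trans to H9, on the face of ring C opposite the C15–C16 bridge; compounds 1 and 26 are taken as commercial.

**Route**

Step 1
Reactants: 1 (R)-5-(hydroxymethyl)dihydrofuran-2(3H)-one
Product: 2 (R)-5-(trityloxymethyl)dihydrofuran-2(3H)-one
Conditions: TrCl, Et3N, DMAP (cat.), CH2Cl2, rt
Reagents that add atoms: trityl chloride, ClC(c1ccccc1)(c1ccccc1)c1ccccc1
Why: O-tritylation of the primary alcohol (SN1 etherification) installs the bulky CH2OTr group that steers both α-alkylations.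

Step 2
Reactants: 2 (R)-5-(trityloxymethyl)dihydrofuran-2(3H)-one; 3 allyl bromide
Product: 4 (5R)-3-allyl-5-(trityloxymethyl)dihydrofuran-2(3H)-one (C3 epimers)
Conditions: LiN(iPr)2, THF, −78 °C; then 3
Reagents that add atoms: none
Why: Lithium enolate alkylation of the butyrolactone; the C3 configuration formed here does not matter because the centre is enolized again in step 3.

Step 3
Reactants: 4 (5R)-3-allyl-5-(trityloxymethyl)dihydrofuran-2(3H)-one; 5 benzyl chloromethyl ether
Product: 6 3-allyl-3-(benzyloxymethyl)-5-(trityloxymethyl)dihydrofuran-2(3H)-one (benzyloxymethyl trans to trityloxymethyl)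
Conditions: LiN(iPr)2, THF, −78 °C; then 5, −78 → −20 °C
Reagents that add atoms: none
Why: Second enolate alkylation creates quaternary C10; the electrophile enters anti to the γ-CH2OTr group across the planar enolate (1,3-induction in γ-substituted butyrolactone enolates), so the future C9 carbon ends trans and the allyl group (future C5–C6) cis to it.

Step 4
Reactants: 6 quaternary lactone
Product: 7 2-allyl-2-(benzyloxymethyl)-5-(trityloxy)pentane-1,4-diol
Conditions: LiAlH4, THF, 0 °C
Reagents that add atoms: none
Why: Hydride reduction of the lactone frees the C2 carbinol and turns the carbonyl carbon into C20H2OH; no stereocentre is touched.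

Step 5
Reactants: 7 diol
Product: 8 C20 mono-TBDPS ether of diol 7
Conditions: TBDPSCl, imidazole, CH2Cl2, 0 °C
Reagents that add atoms: tert-butyldiphenylsilyl chloride, CC(C)(C)[Si](Cl)(c1ccccc1)c1ccccc1
Why: Selective silylation of the primary over the secondary hydroxyl with a bulky silyl chloride.

Step 6
Reactants: 8 mono-TBDPS ether
Product: 10 six-membered lactol (anomers), via open-chain hydroxy aldehyde 9 (not isolated)
Conditions: O3, CH2Cl2/MeOH, −78 °C; then PPh3, −78 °C → rt
Reagents that add atoms: ozone, [O-][O+]=O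
Why: Ozonolysis of the terminal alkene with reductive work-up gives the C6 aldehyde, which closes onto the C2 hydroxyl to the lactol.

Step 7
Reactants: 10 lactol
Product: 11 δ-lactone with CH2OTr on C2
Conditions: (nPr4N)RuO4 (cat.), NMO, 4 Å MS, CH2Cl2, rt
Reagents that add atoms: none
Why: Ley–Griffith oxidation of the lactol gives the δ-lactone with its carbonyl at C6 and its ring oxygen on C2, as the Claisen step needs.

Step 8
Reactants: 11 δ-lactone trityl ether
Product: 12 δ-lactone with CH2OH on C2
Conditions: TsOH·H2O (cat.), MeOH/CH2Cl2, 0 °C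
Reagents that add atoms: none
Why: Acid-catalysed solvolysis of the trityl ether through the stabilized trityl cation, under conditions that leave TBDPS and benzyl ethers intact.

Step 9
Reactants: 12 primary alcohol
Product: 13 δ-lactone C2 carbaldehyde
Conditions: Dess–Martin periodinane, NaHCO3, CH2Cl2, 0 °C → rt
Reagents that add atoms: none
Why: Dess–Martin oxidation under buffered conditions gives the α-acyloxy aldehyde without epimerizing C2.

Step 10
Reactants: 13 aldehyde; 14 2-(triphenylphosphoranylidene)propanal
Product: 15 (E)-enal (methyl cis to C2)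
Conditions: toluene, 60 °C
Reagents that add atoms: none
Why: Wittig olefination with a stabilized ylide gives the (E)-trisubstituted enal, the geometry that later encodes C4.

Step 11
Reactants: 15 (E)-enal
Product: 16 (E)-allylic alcohol
Conditions: NaBH4, CeCl3·7H2O, MeOH, −40 °C
Reagents that add atoms: none
Why: Luche 1,2-reduction of the enal; the δ-lactone is not reduced at low temperature.

Step 12
Reactants: 16 allylic alcohol
Product: 17 Claisen precursor (δ-lactone with (E)-alkenyl group on C2 and C19–OTBS)
Conditions: TBSCl, imidazole, CH2Cl2, 0 °C → rt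
Reagents that add atoms: tert-butyldimethylsilyl chloride, CC(C)(C)[Si](C)(C)Cl
Why: Standard silylation of the primary allylic alcohol.

Step 13
Reactants: 17 Claisen precursor
Product: 20 ring A cyclohexene carboxylic acid, via silyl ketene acetal 18 (not isolated), via trimethylsilyl ester 19 (not isolated)
Conditions: LiN(iPr)2, Me3SiCl/Et3N, THF, −78 °C; then rt → toluene, 100 °C; 1 M HCl work-up
Reagents that add atoms: none
Why: Enolization at C5 (the only α-position) with in-situ silylation gives the cyclic silyl ketene acetal 18, which undergoes the Ireland–Claisen [3,3] shift: C2–O breaks, C4–C5 forms and C2=C3 appears, so the six-membered lactone contracts to the cyclohexene of ring A and C6 becomes the silyl ester 19, hydrolysed on work-up. The closest known reaction type is the ring-contracting ester-enolate Claisen rearrangement of 6-alkenyl tetrahydropyran-2-ones to cyclohex-3-ene carboxylic acids. Ring A closes by suprafacial C–C bond formation through a boat-like, bicyclo[2.2.2]-type transition state, because the two-atom C10–C1 bridge ties C5 to C2 and excludes the chair. C4 is set by the (E) geometry of C3=C4 (methyl cis to C2) together with the (R) carbinol centre C2; C5 follows because the endocyclic ketene acetal has a single geometry and bonds on its ring face; both are thereby tied to C10, which is untouched. The step needs regioselective enolization and tolerance of the congested C10–C5–C4 array; C10 is quaternary, so no second α-site and no β-elimination are open, and the intramolecular concerted mode suits hindered bond formation.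

Step 14
Reactants: 20 ring A acid
Product: 22 cis-fused γ-lactone (C19–O–C6) on the ring A cyclohexene, via hydroxy acid 21 (not isolated)
Conditions: HF·pyridine, THF, 0 °C; then CSA (cat.), CH2Cl2, rt
Reagents that add atoms: none
Why: Fluoride cleavage of the primary TBS ether (TBDPS survives) frees C19–OH, which is cis to the C6 acid on ring A and lactonizes under acid catalysis.

Step 15
Reactants: 22 unsaturated γ-lactone
Product: 23 saturated γ-lactone with free C9 hydroxyl
Conditions: H2 (1 atm), Pd/C, EtOAc, rt
Reagents that add atoms: none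
Why: Heterogeneous hydrogenation saturates C2=C3 and hydrogenolyses the benzyl ether in one operation; no stereocentre is formed.

Step 16
Reactants: 23 C9 alcohol
Product: 24 C9 aldehyde
Conditions: Dess–Martin periodinane, NaHCO3, CH2Cl2, rt
Reagents that add atoms: none
Why: Dess–Martin oxidation of the neopentyl alcohol gives the non-enolizable C9 aldehyde.

Step 17
Reactants: 24 C9 aldehyde
Product: 25 C20 hydroxy C9 aldehyde
Conditions: HF·pyridine, pyridine/THF, rt
Reagents that add atoms: none
Why: Acidic fluoride desilylation frees C20–OH without base, which avoids retro-aldol loss of formaldehyde and translactonization.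

Step 18
Reactants: 26 (4S)-limonene 1,2-oxide (cis/trans mixture)
Product: 28 (S)-3-isopropenyl-6-oxoheptanal, via limonene-1,2-diol 27 (not isolated)
Conditions: HIO4·2H2O, THF/H2O, 0 °C
Reagents that add atoms: water, O
Why: Periodic acid hydrolyses the epoxide to the 1,2-diol and cleaves it (glycol cleavage); the future C13 stereocentre is not involved.

Step 19
Reactants: 28 keto aldehyde
Product: 29 (S)-5-(2,2-dimethoxyethyl)-6-methylhept-6-en-2-one
Conditions: HC(OMe)3, MeOH, PPTS (cat.), 0 °C
Reagents that add atoms: trimethyl orthoformate, COC(OC)OC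
Why: Chemoselective acetalization, since the aldehyde reacts far faster than the methyl ketone.

Step 20
Reactants: 29 keto acetal
Product: 31 (S)-4-(2,2-dimethoxyethyl)-5-methylhex-5-enoic acid, via tribromomethyl ketone 30 (not isolated)
Conditions: Br2, NaOH, dioxane/H2O, 0 °C; then NaH2PO4 to pH 5
Reagents that add atoms: sodium hydroxide, [Na+].[OH-]
Why: Haloform reaction: exhaustive α-bromination of the methyl ketone and hydroxide cleavage give the acid, and the cold basic medium spares the acetal and the 1,1-disubstituted alkene.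

Step 21
Reactants: 25 C20 hydroxy C9 aldehyde; 31 side-chain acid
Product: 32 C20 ester
Conditions: EDC·HCl, DMAP, CH2Cl2, 0 °C → rt
Reagents that add atoms: none
Why: Carbodiimide (Steglich) esterification of the primary alcohol under conditions too mild to open the γ-lactone.

Step 22
Reactants: 32 C20 ester
Product: 33 β-hydroxy spiro δ-lactone (epimers at C8 and C9)
Conditions: LiN(SiMe3)2, THF, −78 °C; NH4Cl (aq)
Reagents that add atoms: none
Why: Intramolecular aldol addition of the ester lithium enolate (C8) to the non-enolizable C9 aldehyde closes the six-membered spiro δ-lactone; the two new centres are removed in step 23.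

Step 23
Reactants: 33 β-hydroxy δ-lactone
Product: 35 C8=C9 unsaturated spiro δ-lactone, via C9 mesylate 34 (not isolated)
Conditions: MsCl, Et3N, CH2Cl2, 0 °C; then DBU, rt
Reagents that add atoms: none
Why: Mesylation and E1cB elimination give the α-substituted α,β-unsaturated δ-lactone; elimination can only go toward C8 because C10 is quaternary.

Step 24
Reactants: 35 unsaturated δ-lactone acetal
Product: 36 unsaturated δ-lactone C11 aldehyde
Conditions: PPTS, acetone/H2O, 50 °C
Reagents that add atoms: water, O
Why: Mild acid hydrolysis of the dimethyl acetal unmasks the C11 aldehyde without touching the isopropenyl group or the lactones.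

Step 25
Reactants: 36 C11 aldehyde
Product: 37 tricyclic C11 alcohol (ring C closed; epimers at C8 and C11)
Conditions: SmI2, t-BuOH, THF/HMPA, −78 °C
Reagents that add atoms: none
Why: SmI2 ketyl–olefin cyclization: the C11 ketyl adds 6-endo to the β-carbon C9 through a chair transition state with the isopropenyl group equatorial, on the C9 face syn to C1 and anti to the bulkier C5 branch, which sets C9; the C8 and C11 centres are reset later.

Step 26
Reactants: 37 tricyclic alcohol
Product: 38 tricyclic C11 ketone
Conditions: Dess–Martin periodinane, NaHCO3, CH2Cl2, rt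
Reagents that add atoms: none
Why: Dess–Martin oxidation gives the C11 ketone; C9 becomes epimerizable, but its configuration (C10 and isopropenyl trans-1,4, both equatorial) is the thermodynamically preferred one.

Step 27
Reactants: 38 tricyclic ketone
Product: 39 tricyclic C11 alcohol with OH cis to the C9–C10 bond
Conditions: LiBH(sBu)3, THF, −78 °C; NH4Cl (aq)
Reagents that add atoms: none
Why: The bulky hydride attacks the cyclohexanone from the equatorial direction and gives the axial alcohol cis to the equatorial C10 substituent, which is the target C11 configuration (equatorial after ring C flips for bridging); lactones are not reduced at −78 °C.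

Step 28
Reactants: 39 tricyclic alcohol
Product: 40 C11 TBS ether and C7 TBS ketene acetal
Conditions: KN(SiMe3)2, TBSCl (in-situ quench), THF/DMPU, −78 → 0 °C
Reagents that add atoms: tert-butyldimethylsilyl chloride, CC(C)(C)[Si](C)(C)Cl
Why: The potassium alkoxide and the δ-lactone enolate are both trapped by TBSCl; C8–H is the accessible α-hydrogen, since C5–H lies between two quaternary carbons.

Step 29
Reactants: 40 silyl ketene acetal
Product: 41 tetracycle with C8 quaternary and exocyclic C16=C17 (C11–OTBS and C15H2)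
Conditions: Pd(OAc)2 (1 equiv), AcOH, DMSO, 45 °C
Reagents that add atoms: none
Why: Oxidative cyclization by divalent palladium: the silyl ketene acetal attacks the activated isopropenyl group (5-exo closure of C8–C15), and β-hydride elimination gives the exocyclic alkene. C8 becomes quaternary on the only face the axial C13 side chain can reach, closing ring D and the bicyclo[3.2.1]octane.

Step 30
Reactants: 41 exo-methylene tetracycle
Product: 42 C15 allylic alcohol
Conditions: SeO2 (cat.), t-BuOOH, CH2Cl2, rt
Reagents that add atoms: tert-butyl hydroperoxide, CC(C)(C)OO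
Why: Allylic oxidation (ene reaction then [2,3] shift) at C15, the only allylic methylene; its configuration is lost in step 31.

Step 31
Reactants: 42 allylic alcohol
Product: 43 16-methylene-15-ketone
Conditions: Dess–Martin periodinane, CH2Cl2, rt
Reagents that add atoms: none
Why: Dess–Martin oxidation of the allylic alcohol to the exocyclic enone.

Step 32
Reactants: 43 exocyclic enone
Product: 44 11-O-TBS guidongnin C
Conditions: H2 (1 atm), Pd/C, EtOAc, rt
Reagents that add atoms: none
Why: Hydrogenation of the exocyclic enone from the exo face of the bicyclo[3.2.1]octane (away from the C9–C11–C12 bridge) places the C16 methyl endo, as in the target.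

Step 33
Reactants: 44 11-O-TBS guidongnin C
Product: 45 guidongnin C
Conditions: HF·pyridine, THF/pyridine, rt
Reagents that add atoms: none
Why: Acidic fluoride cleavage of the secondary silyl ether without epimerizing C16 or opening the lactones.

**Compound list**

1 | (R)-5-(hydroxymethyl)dihydrofuran-2(3H)-one | OC[C@H]1CCC(=O)O1 | starting material
2 | (R)-5-(trityloxymethyl)dihydrofuran-2(3H)-one | O=C1CC[C@H](COC(c2ccccc2)(c2ccccc2)c2ccccc2)O1 | intermediate
3 | allyl bromide | C=CCBr | starting material
4 | (5R)-3-allyl-5-(trityloxymethyl)dihydrofuran-2(3H)-one, C3 epimers | O=C1C(CC=C)C[C@H](COC(c2ccccc2)(c2ccccc2)c2ccccc2)O1 | intermediate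
5 | benzyl chloromethyl ether | ClCOCc1ccccc1 | starting material
6 | 3-allyl-3-(benzyloxymethyl)-5-(trityloxymethyl)dihydrofuran-2(3H)-one, benzyloxymethyl trans to trityloxymethyl | O=C1[C@@](CC=C)(COCc2ccccc2)C[C@H](COC(c2ccccc2)(c2ccccc2)c2ccccc2)O1 | intermediate
7 | 2-allyl-2-(benzyloxymethyl)-5-(trityloxy)pentane-1,4-diol | OC[C@@](CC=C)(COCc1ccccc1)C[C@@H](O)COC(c1ccccc1)(c1ccccc1)c1ccccc1 | intermediate
8 | C20 mono-TBDPS ether of 7 | CC(C)(C)[Si](OC[C@@](CC=C)(COCc1ccccc1)C[C@@H](O)COC(c1ccccc1)(c1ccccc1)c1ccccc1)(c1ccccc1)c1ccccc1 | intermediate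
9 | open-chain hydroxy aldehyde (C6 aldehyde) | O=CC[C@@](COCc1ccccc1)(CO[Si](c1ccccc1)(c1ccccc1)C(C)(C)C)C[C@@H](O)COC(c1ccccc1)(c1ccccc1)c1ccccc1 | intermediate
10 | six-membered lactol, anomers | OC1C[C@@](COCc2ccccc2)(CO[Si](c2ccccc2)(c2ccccc2)C(C)(C)C)C[C@H](COC(c2ccccc2)(c2ccccc2)c2ccccc2)O1 | intermediate
11 | δ-lactone, CH2OTr on C2 | O=C1C[C@@](COCc2ccccc2)(CO[Si](c2ccccc2)(c2ccccc2)C(C)(C)C)C[C@H](COC(c2ccccc2)(c2ccccc2)c2ccccc2)O1 | intermediate
12 | δ-lactone, CH2OH on C2 | O=C1C[C@@](COCc2ccccc2)(CO[Si](c2ccccc2)(c2ccccc2)C(C)(C)C)C[C@H](CO)O1 | intermediate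
13 | δ-lactone C2 carbaldehyde | O=C1C[C@@](COCc2ccccc2)(CO[Si](c2ccccc2)(c2ccccc2)C(C)(C)C)C[C@H](C=O)O1 | intermediate
14 | 2-(triphenylphosphoranylidene)propanal | CC(C=O)=P(c1ccccc1)(c1ccccc1)c1ccccc1 | starting material
15 | δ-lactone with (E)-2-methyl-3-oxoprop-1-enyl on C2 | O=C1C[C@@](COCc2ccccc2)(CO[Si](c2ccccc2)(c2ccccc2)C(C)(C)C)C[C@H](/C=C(\C)C=O)O1 | intermediate
16 | δ-lactone with (E)-3-hydroxy-2-methylprop-1-enyl on C2 | O=C1C[C@@](COCc2ccccc2)(CO[Si](c2ccccc2)(c2ccccc2)C(C)(C)C)C[C@H](/C=C(\C)CO)O1 | intermediate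
17 | Claisen precursor: δ-lactone with (E)-alkenyl on C2, C19–OTBS, C10 carrying CH2OBn (C9) and CH2OTBDPS (C20) | O=C1C[C@@](COCc2ccccc2)(CO[Si](c2ccccc2)(c2ccccc2)C(C)(C)C)C[C@H](/C=C(\C)CO[Si](C)(C)C(C)(C)C)O1 | intermediate
18 | trimethylsilyl ketene acetal of 17 | C[Si](C)(C)OC1=C[C@@](COCc2ccccc2)(CO[Si](c2ccccc2)(c2ccccc2)C(C)(C)C)C[C@H](/C=C(\C)CO[Si](C)(C)C(C)(C)C)O1 | intermediate
19 | trimethylsilyl ester of 20 | C[Si](C)(C)OC(=O)[C@@H]1[C@](C)(CO[Si](C)(C)C(C)(C)C)C=CC[C@]1(COCc1ccccc1)CO[Si](c1ccccc1)(c1ccccc1)C(C)(C)C | intermediate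
20 | ring A cyclohex-3-ene carboxylic acid with C4, C5 and C10 set | OC(=O)[C@@H]1[C@](C)(CO[Si](C)(C)C(C)(C)C)C=CC[C@]1(COCc1ccccc1)CO[Si](c1ccccc1)(c1ccccc1)C(C)(C)C | intermediate
21 | C19 hydroxy acid | OC(=O)[C@@H]1[C@](C)(CO)C=CC[C@]1(COCc1ccccc1)CO[Si](c1ccccc1)(c1ccccc1)C(C)(C)C | intermediate
22 | cis-fused γ-lactone on ring A cyclohexene | O=C1OC[C@]2(C)C=CC[C@](COCc3ccccc3)(CO[Si](c3ccccc3)(c3ccccc3)C(C)(C)C)[C@H]12 | intermediate
23 | saturated γ-lactone, C9 alcohol, C20–OTBDPS | O=C1OC[C@]2(C)CCC[C@](CO)(CO[Si](c3ccccc3)(c3ccccc3)C(C)(C)C)[C@H]12 | intermediate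
24 | C9 aldehyde, C20–OTBDPS | O=C1OC[C@]2(C)CCC[C@](C=O)(CO[Si](c3ccccc3)(c3ccccc3)C(C)(C)C)[C@H]12 | intermediate
25 | C9 aldehyde, C20 alcohol | O=C1OC[C@]2(C)CCC[C@](C=O)(CO)[C@H]12 | intermediate
26 | (4S)-limonene 1,2-oxide, cis/trans mixture | CC12CC[C@@H](CC1O2)C(C)=C | starting material
27 | (4S)-1-methyl-4-(prop-1-en-2-yl)cyclohexane-1,2-diol | CC1(O)CC[C@@H](CC1O)C(C)=C | intermediate
28 | (S)-3-isopropenyl-6-oxoheptanal | CC(=O)CC[C@@H](CC=O)C(C)=C | intermediate
29 | (S)-5-(2,2-dimethoxyethyl)-6-methylhept-6-en-2-one | CC(=O)CC[C@@H](CC(OC)OC)C(C)=C | intermediate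
30 | tribromomethyl ketone of 29 | BrC(Br)(Br)C(=O)CC[C@@H](CC(OC)OC)C(C)=C | intermediate
31 | (S)-4-(2,2-dimethoxyethyl)-5-methylhex-5-enoic acid | OC(=O)CC[C@@H](CC(OC)OC)C(C)=C | intermediate
32 | C20 ester of 25 with 31 | O=C1OC[C@]2(C)CCC[C@](C=O)(COC(=O)CC[C@@H](CC(OC)OC)C(C)=C)[C@H]12 | intermediate
33 | β-hydroxy spiro δ-lactone, epimers at C8 and C9 | O=C1OC[C@]2(C)CCC[C@]3(COC(=O)C(C[C@@H](CC(OC)OC)C(C)=C)C3O)[C@H]12 | intermediate
34 | C9 mesylate of 33 | O=C1OC[C@]2(C)CCC[C@]3(COC(=O)C(C[C@@H](CC(OC)OC)C(C)=C)C3OS(C)(=O)=O)[C@H]12 | intermediate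
35 | C8=C9 unsaturated spiro δ-lactone, C11 dimethyl acetal | O=C1OC[C@]2(C)CCC[C@]3(COC(=O)C(C[C@@H](CC(OC)OC)C(C)=C)=C3)[C@H]12 | intermediate
36 | C8=C9 unsaturated spiro δ-lactone, C11 aldehyde | O=C1OC[C@]2(C)CCC[C@]3(COC(=O)C(C[C@@H](CC=O)C(C)=C)=C3)[C@H]12 | intermediate
37 | tricyclic C11 alcohol, epimers at C8 and C11 | O=C1OC[C@]2(C)CCC[C@]3(COC(=O)C4C[C@H](C(C)=C)CC(O)[C@H]43)[C@H]12 | intermediate
38 | tricyclic C11 ketone, epimers at C8 | O=C1OC[C@]2(C)CCC[C@]3(COC(=O)C4C[C@H](C(C)=C)CC(=O)[C@H]43)[C@H]12 | intermediate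
39 | tricyclic C11 alcohol, OH cis to the C9–C10 bond | O=C1OC[C@]2(C)CCC[C@]3(COC(=O)C4C[C@H](C(C)=C)C[C@@H](O)[C@H]43)[C@H]12 | intermediate
40 | C11 TBS ether, C7 TBS ketene acetal | O=C1OC[C@]2(C)CCC[C@]3(COC(O[Si](C)(C)C(C)(C)C)=C4C[C@H](C(C)=C)C[C@@H](O[Si](C)(C)C(C)(C)C)[C@H]43)[C@H]12 | intermediate
41 | 11-O-TBS 16-methylene tetracycle, C15H2 | C=C1C[C@]23C[C@H]1C[C@@H](O[Si](C)(C)C(C)(C)C)[C@H]2[C@@]1(CCC[C@@]2(C)COC(=O)[C@H]21)COC3=O | intermediate
42 | 11-O-TBS 15-hydroxy-16-methylene tetracycle, C15 epimers | C=C1C(O)[C@]23C[C@H]1C[C@@H](O[Si](C)(C)C(C)(C)C)[C@H]2[C@@]1(CCC[C@@]2(C)COC(=O)[C@H]21)COC3=O | intermediate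
43 | 11-O-TBS 16-methylene-15-ketone | C=C1C(=O)[C@]23C[C@H]1C[C@@H](O[Si](C)(C)C(C)(C)C)[C@H]2[C@@]1(CCC[C@@]2(C)COC(=O)[C@H]21)COC3=O | intermediate
44 | 11-O-TBS guidongnin C | C[C@H]1C(=O)[C@]23C[C@H]1C[C@@H](O[Si](C)(C)C(C)(C)C)[C@H]2[C@@]1(CCC[C@@]2(C)COC(=O)[C@H]21)COC3=O | intermediate
45 | guidongnin C | C[C@H]1C(=O)[C@]23C[C@H]1C[C@@H](O)[C@H]2[C@@]1(CCC[C@@]2(C)COC(=O)[C@H]21)COC3=O | target

**Step count and risks**

Total step count: 33. Longest linear sequence: 30 (steps 1–17 and 21–33); the side-chain branch is steps 18–20.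

Steps most likely to fail:

Step 13 (key step). The boat transition state must join C5, which sits next to quaternary C10, to the fully substituted C4; the ketene acetal may instead be consumed by C-silylation or by hydrolysis back to the lactone. The fallback is an acyclic Ireland–Claisen rearrangement followed by ring-closing metathesis; it sets out from 12 and returns at 20. Alcohol 12 is converted (I2, PPh3, imidazole) into the iodide F1, and zinc dust in AcOH/EtOH opens the lactone by reductive β-elimination to the alkenoic acid F2. Separately, prenyl acetate is oxidized at its (E)-methyl group (SeO2, t-BuOOH) to (E)-4-hydroxy-3-methylbut-2-enyl acetate F3, silylated (TBSCl, imidazole) to the silyl ether acetate F4 and deacetylated (K2CO3, MeOH) to the allylic alcohol F5. Esterification of F2 with F5 (EDC, DMAP) gives the allyl ester F6. Its (Z)-silyl ketene acetal (LiN(iPr)2, THF/DMPU, Me3SiCl, −78 °C → rt) rearranges through a chair transition state to the diene acid F7, forming C4–C5 with the required relative configuration; the sense relative to C10 is not controlled in this open-chain version and the isomers would be separated. Ring-closing metathesis of the vinyl and allyl groups of F7 (second-generation Grubbs catalyst (H2IMes)(PCy3)Cl2Ru=CHPh, CH2Cl2, 40 °C) closes ring A at C2=C3 and gives 20.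

Step 22. The ester must be deprotonated in the presence of its own hindered aldehyde; amide addition to the aldehyde or retro-aldol reversal of the lithium aldolate may prevent ring closure. The fallback is an intermolecular aldol addition with a preformed enolate, then lactonization; it sets out from 24 and 31 and returns at 33. Acid 31 is methylated (Me3SiCHN2, MeOH/toluene) to the methyl ester F8, whose lithium enolate (LiN(iPr)2, THF, −78 °C) adds to aldehyde 24 to give the β-hydroxy ester F9. HF·pyridine then removes the TBDPS group, and the freed C20 hydroxyl lactonizes onto the methyl ester (CSA cat., toluene, 60 °C) to give 33.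

Step 27. Facial selectivity may be poor if the neighbouring quaternary C10 and the fused lactone hinder the equatorial trajectory, so that axial hydride delivery gives the C11 epimer. The fallback is Mitsunobu inversion; it sets out from 38 and returns at 39. Ketone 38 is reduced with NaBH4 (MeOH, −20 °C) to the equatorial 11-epi alcohol F10 (also the epimer expected to predominate in 37). Mitsunobu reaction with chloroacetic acid (PPh3, DIAD, toluene) gives the inverted chloroacetate F11, and thiourea with NaHCO3 in EtOH removes the chloroacetyl group under near-neutral conditions to give 39.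

Further compounds
F1 | step 13 | δ-lactone with CH2I on C2 | O=C1C[C@@](COCc2ccccc2)(CO[Si](c2ccccc2)(c2ccccc2)C(C)(C)C)C[C@H](CI)O1
F2 | step 13 | 3-(benzyloxymethyl)-3-(tert-butyldiphenylsilyloxymethyl)hex-5-enoic acid | OC(=O)C[C@@](COCc1ccccc1)(CO[Si](c1ccccc1)(c1ccccc1)C(C)(C)C)CC=C
F3 | step 13 | (E)-4-hydroxy-3-methylbut-2-enyl acetate | CC(=O)OC/C=C(\C)CO
F4 | step 13 | (E)-4-(tert-butyldimethylsilyloxy)-3-methylbut-2-enyl acetate | CC(=O)OC/C=C(\C)CO[Si](C)(C)C(C)(C)C
F5 | step 13 | (E)-4-(tert-butyldimethylsilyloxy)-3-methylbut-2-en-1-ol | OC/C=C(\C)CO[Si](C)(C)C(C)(C)C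
F6 | step 13 | allyl ester of F2 with F5 | O=C(C[C@@](COCc1ccccc1)(CO[Si](c1ccccc1)(c1ccccc1)C(C)(C)C)CC=C)OC/C=C(\C)CO[Si](C)(C)C(C)(C)C
F7 | step 13 | open-chain diene acid with C4–C5 formed | OC(=O)[C@H]([C@](C)(CO[Si](C)(C)C(C)(C)C)C=C)[C@@](COCc1ccccc1)(CO[Si](c1ccccc1)(c1ccccc1)C(C)(C)C)CC=C
F8 | step 22 | methyl (S)-4-(2,2-dimethoxyethyl)-5-methylhex-5-enoate | COC(=O)CC[C@@H](CC(OC)OC)C(C)=C
F9 | step 22 | β-hydroxy methyl ester from 24 and F8, epimers at C8 and C9 | O=C1OC[C@]2(C)CCC[C@](C(O)C(C[C@@H](CC(OC)OC)C(C)=C)C(=O)OC)(CO[Si](c3ccccc3)(c3ccccc3)C(C)(C)C)[C@H]12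
F10 | step 27 | tricyclic 11-epi alcohol | O=C1OC[C@]2(C)CCC[C@]3(COC(=O)C4C[C@H](C(C)=C)C[C@H](O)[C@H]43)[C@H]12
F11 | step 27 | C11 chloroacetate with inverted configuration | O=C1OC[C@]2(C)CCC[C@]3(COC(=O)C4C[C@H](C(C)=C)C[C@@H](OC(=O)CCl)[C@H]43)[C@H]12
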